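**Strategy.** Everything rests on the C9–C10 disconnection of cyclopentane ring B (C5, C6, C8, C9, C10). The key step closes it as the last ring of the carbon skeleton: a σ-dienyl radical at C10 of a finished ring A adds 5-exo to the C9=C11 alkene of a finished bicyclo[3.2.1]octene (rings C and D). The step exploits the open exo face of that bicycle, which fixes C9, while C10 stays sp2. The 1(10),2-diene so retained later takes up O2 and the C19 acid to give the lactone, the 1β-hydroxyl and the epoxide. The precursor is a 9,10-seco bromodiene, assembled by decarboxylative radical union of two Birch-derived fragments through C6–C8.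

Key step: step 10

Remark: gibberellin numbering (C1–C19; α/β as in the target, lactone bridge α) is used for all intermediates. In both resolutions the hand of the amine is chosen so that the less soluble salt carries the enantiomer drawn.

Step 1
Reactants: 1 3-methoxybenzoic acid; 2 3-bromoprop-1-yne
Product: 4 rac-5-oxo-1-(prop-2-yn-1-yl)cyclohex-2-ene-1-carboxylic acid, via enol ether acid 3 (not isolated)
Conditions: Li, NH3(l)/THF, −78 °C; 2; NH4Cl; aq. oxalic acid, THF, 0 °C
Reagents that add atoms: water, O
Why: Birch reduction–alkylation propargylates the carboxylate dienolate at the ipso carbon (creating C8), and mild acid hydrolyses the enol ether to the C13 ketone without moving the C9=C11 alkene.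

Step 2
Reactants: 4 rac-5-oxo-1-(prop-2-yn-1-yl)cyclohex-2-ene-1-carboxylic acid
Product: 5 (S)-5-oxo-1-(prop-2-yn-1-yl)cyclohex-2-ene-1-carboxylic acid
Conditions: 1-phenylethylamine (whichever enantiomer delivers 5), EtOAc/EtOH, fractional crystallisation; 1 M HCl
Reagents that add atoms: none
Why: Classical resolution through diastereomeric ammonium salts should deliver the single C8 configuration.

Step 3
Reactants: 5 (S)-5-oxo-1-(prop-2-yn-1-yl)cyclohex-2-ene-1-carboxylic acid
Product: 6 (1S,5S)-5-hydroxy-6-methylidenebicyclo[3.2.1]oct-2-ene-1-carboxylic acid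
Conditions: NaH (1 equiv); SmI2 (3 equiv), HMPA, t-BuOH, THF, 0 °C; 1 M HCl
Reagents that add atoms: none
Why: SmI2-mediated ketyl–alkyne reductive cyclisation (5-exo-dig) joins C13 to C16 and gives the 13-hydroxyl and the 16-methylene; the one-carbon link through C14 allows only the bridged closure, so C13 follows from C8.

Step 4
Reactants: 1 3-methoxybenzoic acid; 7 iodomethane
Product: 8 rac-3-methoxy-1-methylcyclohexa-2,5-diene-1-carboxylic acid
Conditions: Li, NH3(l)/THF, −78 °C; 7; NH4Cl; aq. NaH2PO4 (pH 5), 0 °C
Reagents that add atoms: none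
Why: Birch reduction–alkylation methylates the dienolate at the ipso carbon (creating C4) and keeps the C5=C10 enol ether and the C2=C3 alkene.

Step 5
Reactants: 8 rac-3-methoxy-1-methylcyclohexa-2,5-diene-1-carboxylic acid
Product: 9 (R)-3-methoxy-1-methylcyclohexa-2,5-diene-1-carboxylic acid
Conditions: 1-phenylethylamine (whichever enantiomer delivers 9), acetone, fractional crystallisation; cold aq. citric acid
Reagents that add atoms: none
Why: Classical resolution through diastereomeric ammonium salts should deliver the single C4 configuration (4β-methyl, 4α-carboxyl).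

Step 6
Reactants: 9 (R)-3-methoxy-1-methylcyclohexa-2,5-diene-1-carboxylic acid
Product: 10 methyl (R)-3-methoxy-1-methylcyclohexa-2,5-diene-1-carboxylate
Conditions: TMSCHN2, toluene/MeOH, 0 °C
Reagents that add atoms: (trimethylsilyl)diazomethane, C[Si](C)(C)C=[N+]=[N-]
Why: O-methylation of the acid under neutral conditions spares the acid-labile enol ether.

Step 7
Reactants: 10 methyl (R)-3-methoxy-1-methylcyclohexa-2,5-diene-1-carboxylate; 11 methyl glyoxylate
Product: 14 methyl (1R,6Z)-6-(2-methoxy-2-oxoethylidene)-1-methyl-5-oxocyclohex-2-ene-1-carboxylate, via ene adduct 12 (not isolated), via hydroxy ketone 13 (not isolated)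
Conditions: 11, Sc(OTf)3 (5 mol %), CH2Cl2, −40 °C; aq. oxalic acid, THF, 0 °C; MsCl, Et3N, CH2Cl2, 0 °C
Reagents that add atoms: water, O
Why: A glyoxylate-ene reaction at C5, the only nucleophilic carbon of the enol ether, brings in C6 and C7; hydrolysis of the transposed dienol ether and E1cB dehydration then give the keto-acrylate without touching C4.

Step 8
Reactants: 6 (1S,5S)-5-hydroxy-6-methylidenebicyclo[3.2.1]oct-2-ene-1-carboxylic acid; 14 methyl (1R,6Z)-6-(2-methoxy-2-oxoethylidene)-1-methyl-5-oxocyclohex-2-ene-1-carboxylate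
Product: 15 9,10-seco keto diester (5β-H; 6-epi drawn)
Conditions: Ir[dF(CF3)ppy]2(dtbbpy)PF6 (1 mol %), K2HPO4, DMF, 450 nm LEDs, rt
Reagents that add atoms: none
Why: In this photoredox decarboxylative Giese addition the bridgehead C8 radical from 6 adds to the unhindered C6 terminus of the keto-acrylate; the epimerisable C5 centre, formed on enolate protonation, should settle with the side chain equatorial and cis to the axial C19 ester, while C6 forms as a mixture that converges in step 11.

Step 9
Reactants: 15 9,10-seco keto diester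
Product: 16 9,10-seco dienyl bromide (10-bromo-1(10),2-diene)
Conditions: (PhO)3P, Br2 (2.5 equiv each), Et3N, CH2Cl2, −60 °C to reflux; aq. NaHCO3 work-up
Reagents that add atoms: bromine (as its triphenyl phosphite adduct), BrBr
Why: The ketone is converted to the vinyl bromide through an enol phosphonium salt, enolisation toward the allylic, unhindered C1 giving the conjugated bromodiene and leaving C5 untouched, while the bridgehead 13-hydroxyl cannot be displaced and is returned from its alkoxyphosphonium salt on aqueous work-up.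

Step 10
Reactants: 16 9,10-seco dienyl bromide
Product: 17 dimethyl 13-hydroxy-6-epi-20-norgibberella-1(10),2,16-triene-7,19-dioate
Conditions: Bu3SnH (1.3 equiv, syringe pump), AIBN (0.2 equiv), benzene (0.01 M), 80 °C
Reagents that add atoms: none
Why: Bu3Sn• abstracts bromine to give the σ-dienyl radical at C10, which adds to C9 of the C9=C11 alkene, and the resulting C11 radical is reduced by Bu3SnH; the closest known reaction type is the tin-hydride vinyl radical cyclisation. Ring B (C5–C6–C8–C9–C10) closes in the 5-exo-trig mode, which should outpace 6-endo attack at C11 and attack on the distal C16 methylene. The new stereocentre C9 is controlled by the bicyclo[3.2.1]octene: the radical should enter on the face anti to the C15–C16 bridge, giving the 9β-H, cis B/C junction. C10 stays sp2, so no A/B junction is set here, and both C6 epimers cyclise alike. The step needs cyclisation to beat direct reduction and 1,5-hydrogen shifts of the vinyl radical, which the short C5–C6–C8 tether and slow addition of the stannane should secure.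

Step 11
Reactants: 17 dimethyl 13-hydroxy-6-epi-20-norgibberella-1(10),2,16-triene-7,19-dioate
Product: 18 dimethyl 13-hydroxy-20-norgibberella-1(10),2,16-triene-7,19-dioate
Conditions: NaOMe (0.2 equiv), MeOH, 50 °C
Reagents that add atoms: none
Why: Base-mediated epimerisation α to the C7 ester should funnel both C6 epimers to the 6β-ester, which sits trans to C4 on ring B and so avoids the clash with the 4α-ester.

Step 12
Reactants: 18 dimethyl 13-hydroxy-20-norgibberella-1(10),2,16-triene-7,19-dioate
Product: 19 13-hydroxy-20-norgibberella-1(10),2,16-triene-7,19-dioic acid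
Conditions: LiSPr, HMPA, 50 °C; cold 0.5 M HCl
Reagents that add atoms: none
Why: SN2 demethylation by thiolate cleaves both hindered methyl esters without touching the diene or C6.

Step 13
Reactants: 19 13-hydroxy-20-norgibberella-1(10),2,16-triene-7,19-dioic acid
Product: 20 3β,10β-epidioxy-13-hydroxy-20-norgibberella-1,16-diene-7,19-dioic acid
Conditions: O2, tetraphenylporphyrin (1 mol %), 590 nm LEDs, CH2Cl2, −30 °C
Reagents that add atoms: dioxygen, O=O
Why: Singlet oxygen should add [4+2] to the s-cis diene from the β face, because the α face is screened at C3 by the pseudo-axial C19 carboxyl and at C10 by C11; the isolated C16 methylene reacts far more slowly.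

Step 14
Reactants: 20 3β,10β-epidioxy-13-hydroxy-20-norgibberella-1,16-diene-7,19-dioic acid
Product: 22 2β,3β-epoxy-1β,13-dihydroxy-20-norgibberell-16-ene-7,19-dioic acid 19,10-lactone (the target gibberellin), via bis-epoxide 21 (not isolated)
Conditions: Co(TPP) (5 mol %, tetraphenylporphyrin complex of divalent cobalt), CH2Cl2, −20 °C to rt; PPTS (cat.), rt
Reagents that add atoms: none
Why: Cobalt-porphyrin-induced O–O homolysis rearranges the endoperoxide to the all-β syn-bis-epoxide, and the C19 acid then opens the tertiary C10 end of the 1,10-epoxide from the α face (5-exo, inversion), setting the 10α-lactone and 1β-hydroxyl and leaving the 2β,3β-epoxide.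

**Compound list**

1 | 3-methoxybenzoic acid | COc1cccc(c1)C(=O)O | starting material
2 | 3-bromoprop-1-yne | C#CCBr | starting material
3 | rac-3-methoxy-1-(prop-2-yn-1-yl)cyclohexa-2,5-diene-1-carboxylic acid | COC1=CC(CC#C)(C(=O)O)C=CC1 | intermediate
4 | rac-5-oxo-1-(prop-2-yn-1-yl)cyclohex-2-ene-1-carboxylic acid | O=C(O)C1(CC#C)CC(=O)CC=C1 | intermediate
5 | (S)-5-oxo-1-(prop-2-yn-1-yl)cyclohex-2-ene-1-carboxylic acid | C#CC[C@]1(C(=O)O)CC(=O)CC=C1 | intermediate
6 | (1S,5S)-5-hydroxy-6-methylidenebicyclo[3.2.1]oct-2-ene-1-carboxylic acid (rings C and D; carboxyl on C8) | C=C1C[C@]2(C(=O)O)C[C@@]1(O)CC=C2 | intermediate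
7 | iodomethane | CI | starting material
8 | rac-3-methoxy-1-methylcyclohexa-2,5-diene-1-carboxylic acid | COC1=CC(C)(C(=O)O)C=CC1 | intermediate
9 | (R)-3-methoxy-1-methylcyclohexa-2,5-diene-1-carboxylic acid | O=C(O)[C@@]1(C)C=C(OC)CC=C1 | intermediate
10 | methyl (R)-3-methoxy-1-methylcyclohexa-2,5-diene-1-carboxylate | COC(=O)[C@@]1(C)C=C(OC)CC=C1 | intermediate
11 | methyl glyoxylate | COC(=O)C=O | starting material
12 | methyl (1R)-6-(1-hydroxy-2-methoxy-2-oxoethyl)-5-methoxy-1-methylcyclohexa-2,4-diene-1-carboxylate (mixture at C5 and C6) | COC(=O)[C@]1(C)C=CC=C(OC)C1C(O)C(=O)OC | intermediate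
13 | methyl (1R)-6-(1-hydroxy-2-methoxy-2-oxoethyl)-1-methyl-5-oxocyclohex-2-ene-1-carboxylate (mixture at C5 and C6) | COC(=O)[C@]1(C)C=CCC(=O)C1C(O)C(=O)OC | intermediate
14 | methyl (1R,6Z)-6-(2-methoxy-2-oxoethylidene)-1-methyl-5-oxocyclohex-2-ene-1-carboxylate | COC(=O)[C@]1(C)C=CCC(=O)/C1=C\C(=O)OC | intermediate
15 | 9,10-seco keto diester: methyl 2-[(1S,5S)-5-hydroxy-6-methylidenebicyclo[3.2.1]oct-2-en-1-yl]-2-[2-(methoxycarbonyl)-2-methyl-6-oxocyclohex-3-en-1-yl]acetate; 4α-CO2Me, 4β-Me, 5β-H, C6 drawn as 6-epi | C=C1C[C@]2([C@H](C(=O)OC)[C@H]3C(=O)CC=C[C@@]3(C)C(=O)OC)C[C@@]1(O)CC=C2 | intermediate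
16 | 9,10-seco dienyl bromide: as 15 with C10(Br)=C1–C2=C3 in place of the C10 ketone | C=C1C[C@]2([C@H](C(=O)OC)[C@H]3C(Br)=CC=C[C@@]3(C)C(=O)OC)C[C@@]1(O)CC=C2 | intermediate
17 | dimethyl 13-hydroxy-6-epi-20-norgibberella-1(10),2,16-triene-7,19-dioate (5β-H, 9β-H, 6α-CO2Me) | C=C1C[C@]23C[C@@]1(O)CC[C@H]2C1=CC=C[C@@](C)(C(=O)OC)[C@H]1[C@H]3C(=O)OC | intermediate
18 | dimethyl 13-hydroxy-20-norgibberella-1(10),2,16-triene-7,19-dioate (6β-CO2Me) | C=C1C[C@]23C[C@@]1(O)CC[C@H]2C1=CC=C[C@@](C)(C(=O)OC)[C@H]1[C@@H]3C(=O)OC | intermediate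
19 | 13-hydroxy-20-norgibberella-1(10),2,16-triene-7,19-dioic acid | C=C1C[C@]23C[C@@]1(O)CC[C@H]2C1=CC=C[C@@](C)(C(=O)O)[C@H]1[C@@H]3C(=O)O | intermediate
20 | 3β,10β-epidioxy-13-hydroxy-20-norgibberella-1,16-diene-7,19-dioic acid | C=C1C[C@]23C[C@@]1(O)CC[C@H]2[C@@]12OO[C@@H](C=C1)[C@@](C)(C(=O)O)[C@H]2[C@@H]3C(=O)O | intermediate
21 | 1β,10β:2β,3β-diepoxy-13-hydroxy-20-norgibberell-16-ene-7,19-dioic acid | C=C1C[C@]23C[C@@]1(O)CC[C@H]2[C@@]12O[C@@H]1[C@@H]1O[C@@H]1[C@@](C)(C(=O)O)[C@H]2[C@@H]3C(=O)O | intermediate
22 | 2β,3β-epoxy-1β,13-dihydroxy-20-norgibberell-16-ene-7,19-dioic acid 19,10-lactone (the target gibberellin) | C=C1C[C@]23C[C@@]1(O)CC[C@H]2[C@@]12OC(=O)[C@@](C)([C@H]1[C@@H]3C(=O)O)[C@H]1O[C@H]1[C@H]2O | target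

**Totals.** 14 steps in all; the longest linear sequence is 11 steps (steps 4–14).

**Steps most likely to fail**

Step 8 is the weakest point. The risk is poor facial control when the C5 enolate is protonated, so that 15 forms as a C5 epimer mixture; the preference argued above is small. The fallback sets C5 thermodynamically on a lactone template and sets out from 15 as that mixture. PhSH and BF3·OEt2 in CH2Cl2 at 0 °C should convert it to the bridged O,S-ketal lactone F1. In this step the thionium ion at C10 is captured by the C19 ester with loss of its methyl group. C5 can equilibrate through the vinyl sulfide, and the side chain should settle on the lactone side of the one-carbon bridge. Iodomethane and NaHCO3 in aqueous MeCN then unmask keto acid F2 without enolisation toward C5, and TMSCHN2 comes back to the route at 15 as a single C5 epimer.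

Step 9 may suffer from sluggish or non-regioselective enol activation of the hindered ketone, or from HBr addition to the diene. The fallback sets out from 15. Hydrazine hydrate in EtOH should give hydrazone F3. Iodine and tetramethylguanidine in THF (Barton vinyl iodide synthesis) should then give dienyl iodide F4. Under the conditions of step 10, F4 comes back to the route at 17.

Step 13 may be diverted by ene-type hydroperoxidation at the trisubstituted alkene, or the hindered diene may react too slowly in the [4+2] mode. The fallback sets out from 19 and introduces the oxygens stepwise. Dimethyldioxirane in acetone at −78 °C should epoxidise the electron-rich 1(10)-alkene from the β face to the 1β,10β-epoxide F5, which is not isolated. The C19 acid opens F5 at C10 to give the 1β-hydroxy lactone F6. VO(acac)2 with t-BuOOH in CH2Cl2 then directs the 2β,3β-epoxidation from the 1β-hydroxyl and comes back to the route at 22. The bridgehead 13-hydroxyl lies nearly in the plane of the C16 methylene and should not deliver the oxidant to it.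

**Further compounds**

F1 | step 8 | bridged O,S-ketal lactone: 10-phenylthio-19,10-lactone of the 9,10-seco C7 methyl ester (5β-H, side chain on the lactone side) | C=C1C[C@]2([C@H](C(=O)OC)[C@H]3[C@]4(Sc5ccccc5)CC=C[C@@]3(C)C(=O)O4)C[C@@]1(O)CC=C2
F2 | step 8 | 9,10-seco keto acid: as 15 with a free C19 carboxylic acid | C=C1C[C@]2([C@H](C(=O)OC)[C@H]3C(=O)CC=C[C@@]3(C)C(=O)O)C[C@@]1(O)CC=C2
F3 | step 9 | C10 hydrazone of 15 | C=C1C[C@]2([C@H](C(=O)OC)[C@H]3C(=NN)CC=C[C@@]3(C)C(=O)OC)C[C@@]1(O)CC=C2
F4 | step 9 | 9,10-seco dienyl iodide: as 16 with iodine at C10 | C=C1C[C@]2([C@H](C(=O)OC)[C@H]3C(I)=CC=C[C@@]3(C)C(=O)OC)C[C@@]1(O)CC=C2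
F5 | step 13 | 1β,10β-epoxy-13-hydroxy-20-norgibberella-2,16-diene-7,19-dioic acid | C=C1C[C@]23C[C@@]1(O)CC[C@H]2[C@@]12O[C@@H]1C=C[C@@](C)(C(=O)O)[C@H]2[C@@H]3C(=O)O
F6 | step 13 | 1β,13-dihydroxy-20-norgibberella-2,16-diene-7,19-dioic acid 19,10-lactone | C=C1C[C@]23C[C@@]1(O)CC[C@H]2[C@@]12OC(=O)[C@@](C)([C@H]1[C@@H]3C(=O)O)C=C[C@H]2O
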